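The chemist who runs these four flasks wants target, and you are asked what the timing of each charge is worth.

common to all: free catalyst 0.41 mol%; time 2.0 min

| charge | starting material | second substrate | remark |
|---|---|---|---|
| teal | 0.095 M | 1.00 equiv (in portions, 4, over 80 s) | first portion at the start, last at 80 s |
| red | 0.095 M | 1.00 equiv (fed, over 80 s) | all else is in the flask from the start; the feed brings no volume worth counting |
| green | 0.095 M (fed, over 80 s) | 1.00 equiv | all else is in the flask from the start; the feed brings no volume worth counting |
| ochre | 0.095 M | 1.00 equiv | everything together at the start |

    starting material + free catalyst ⇌ catalyst intermediate A (K1 = 250 M⁻¹, k1 = 2600 M⁻¹ s⁻¹)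
    catalyst intermediate A → free catalyst + target (k2 = 34 s⁻¹)
    second substrate + free catalyst ⇌ catalyst intermediate B (K3 = 7.9 M⁻¹, k3 = 17000 M⁻¹ s⁻¹)
    catalyst intermediate B → free catalyst + second product (k4 = 9.9 s⁻¹)
    crystals ⇌ target, rate k5*(cs5 - [target]) while solid is left; crystals form when [target] > cs5 (cs5 = 0.060 M, k5 = 9.0 s⁻¹)
    starting material + target → side product (k6 = 0.37 M⁻¹ s⁻¹)

- in percentages every species weighs as the starting material in it: one side product counts as two
- for target the crystals are counted in
- as a solid, counted per litre of solution: crystals
- run time (teal): 2.0 min

- which flask leads in amount of target, in percent of the starting material charged ("all alike" within 1.5 percentage points) (teal / red / green / ochre / all alike)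
- how much target is there at the end, in percent of the starting material charged: teal
- how much target is there at the end, in percent of the starting material charged: red
- how much target is there at the end, in percent of the starting material charged: green
- how much target is there at the end, in percent of the starting material charged: ochre

Begin with the balance of the starting material. A unit leaves through the catalyst as target, or it meets target and forms side product, which costs two units of yield. Divide the side rate by the catalytic rate and you get the leak, the side events per target made:

leak = side rate constant × [target] × (half-speed level + [starting material]) / top speed

The top speed is the catalyst charge times the rate constant of its release of target, 0.0132 M s⁻¹. The half-speed level, the apparent Michaelis constant, is 0.0299 M with the second substrate at its charge, and it shrinks as less second substrate competes for catalyst.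

In my reckoning, dissolved target stops at 0.060 M. I count no second substrate for red and one portion for teal, and I hold the full charge for green. In green, starting material sits where the catalyst keeps pace with the feed, at 0.00294 M.

| flask | half-speed level | leak when target reaches solubility | leak at the end of the starting material | toll |
|---|---|---|---|---|
| ochre | 0.0299 M | 0.109 | 0.0501 | 12.7 % |
| teal | 0.0203 M | 0.0927 | 0.0340 | 10.5 % |
| red | 0.0171 M | 0.0873 | 0.0286 | 9.78 % |
| green | 0.0299 M | 0.0550 | 0.0550 | 7.53 % |

Read the last column first. The toll, twice the mean leak along the starting material consumed, is the percentage by which target falls short of the charge. Now set ochre against green: when target reaches solubility, ochre leaks 0.109, higher than the 0.0550 of green, and in my reckoning ochre then holds 0.0350 M of starting material and green 0.00294 M. In my reckoning red saves 2.9 percentage points on ochre and teal 2.2 points, with their lower half-speed level, and green saves more than either, 5.2 points.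

So I expect target of 87.3 % in ochre, 89.5 % in teal, 90.2 % in red and 92.5 % in green. Green leads red by 2.2 points, which is more than the margin.

The forecast names green, with 88 % for teal, 88.4 % for red, 93.5 % for green and 86 % for ochre, on the ground that “Feeding the starting material keeps it at only a few mM, which minimises that side reaction and puts green clearly ahead”. It places green higher than I do and red lower.

The simulation gives green as the leader, with 88.9 % for teal, 89.3 % for red, 94.7 % for green and 87.2 % for ochre. Ochre holds side product of 12.8 % against its toll of 12.7 %. The main reason for its shortfall is the step from starting material and target to side product: with that step struck out, ochre gives 100 % instead of 87.2 %. In the reckoning the toll goes inversely with top speed while the other charges are held, so the neighbour of ochre charged with 0.25 mol% of free catalyst reckons at 20.9 %, and that flask holds side product of 19.3 %.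

The constants are assumed; the rest is arithmetic.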